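The route disconnects benzo ring D (C4a'', C5''–C8'', C8a'') of the apigenin half at C7''–C8'' and C4a''–C5''. The feature used is that ring D is a phloroglucinol annulated to pyranone ring E, with the ring-B-bearing carbon C8'' as direct neighbour of C8a''; C8'' is therefore brought in as the CH2 group of a 2-benzyl-6-aryl-4-pyranone, and the hindered C3'–C8'' biaryl bond is inherited from an arylacetic acid instead of being forged by cross-coupling. In one operation this CH2 is acylated by a malonyl half-ester chloride and Claisen closure at C4a'' delivers the 8-aryl-5,7-dihydroxyflavone. The 7-methoxyflavone half is then attached at the ring-B bromide by borylation and oxidative Heck coupling.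

Key step: step 5

Numbering: C2–C8a for the 7-methoxyflavone half, C1'–C6' for its phenol ring B, C2''–C8a'' for the apigenin half (benzo ring D, pyranone ring E), C1'''–C6''' for its 4-hydroxyphenyl ring.
Assumptions: the target has no stereocentre and its SMILES fixes no axial configuration, so none is set; 2-(5-bromo-2-hydroxyphenyl)acetic acid and 5,7-dihydroxy-4H-chromen-4-one are taken as catalogue compounds.

Step 1
Reactants: 1 1-[4-(benzyloxy)phenyl]ethanone
Product: 2 1-[4-(benzyloxy)phenyl]butane-1,3-dione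
Conditions: NaH (2.2 equiv), EtOAc (3 equiv), THF, 0 °C to reflux; then 1 M HCl
Reagents that add atoms: ethyl acetate, CCOC(C)=O
Why: Crossed Claisen condensation of the methyl ketone enolate with ethyl acetate, driven to completion because the second equivalent of NaH converts the β-diketone into its enolate.

Step 2
Reactants: 3 2-(5-bromo-2-hydroxyphenyl)acetic acid
Product: 4 benzyl 2-[2-(benzyloxy)-5-bromophenyl]acetate
Conditions: BnBr (2.3 equiv), K2CO3 (3 equiv), DMF, 50 °C
Reagents that add atoms: benzyl bromide, BrCc1ccccc1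
Why: Double SN2 benzylation (Williamson ether synthesis at the phenoxide, O-alkylation of the carboxylate) in one pot; K2CO3 is too weak to enolise the arylacetate, so C-benzylation is not expected.

Step 3
Reactants: 2 1-[4-(benzyloxy)phenyl]butane-1,3-dione; 4 benzyl 2-[2-(benzyloxy)-5-bromophenyl]acetate
Product: 5 1-[2-(benzyloxy)-5-bromophenyl]-6-[4-(benzyloxy)phenyl]hexane-2,4,6-trione
Conditions: 2 (2.2 equiv), LiN(i-Pr)2 (4.5 equiv), THF, 0 °C; then 4 (1.0 equiv), −78 to 0 °C; then 1 M HCl
Reagents that add atoms: none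
Why: Claisen-type γ-acylation of a β-diketone dianion, in which the terminal and most basic carbanion attacks the ester carbonyl; the second equivalent of dianion takes up the more acidic triketone, and adding the ester to excess dianion at −78 °C favours carbonyl addition over proton transfer from the benzylic CH2 of 4.

Step 4
Reactants: 5 1-[2-(benzyloxy)-5-bromophenyl]-6-[4-(benzyloxy)phenyl]hexane-2,4,6-trione
Product: 6 2-[2-(benzyloxy)-5-bromobenzyl]-6-[4-(benzyloxy)phenyl]-4H-pyran-4-one
Conditions: TsOH·H2O (0.1 equiv), toluene, reflux, Dean–Stark trap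
Reagents that add atoms: none
Why: Acid-catalysed cyclodehydration of a 1,3,5-triketone (enol oxygen adds to the distal ketone, then loss of water), which gives the same 2,6-disubstituted 4-pyranone from either end and is mild enough for aryl benzyl ethers.

Step 5
Reactants: 6 2-[2-(benzyloxy)-5-bromobenzyl]-6-[4-(benzyloxy)phenyl]-4H-pyran-4-one; 7 methyl 3-chloro-3-oxopropanoate
Product: 9 8-[2-(benzyloxy)-5-bromophenyl]-2-[4-(benzyloxy)phenyl]-5,7-dihydroxy-4H-chromen-4-one, via β-keto ester 8 (not isolated)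
Conditions: LiN(SiMe3)2 (2.2 equiv), THF, −78 °C; 7 (1.1 equiv) added slowly; LiN(SiMe3)2 (1.5 equiv), MgBr2·OEt2 (2 equiv), −78 °C to reflux; then 1 M HCl
Reagents that add atoms: none
Why: Proposed new method: deprotonation of the CH2 group of 6 by LiN(SiMe3)2 should be easy because the anion is benzylic and at the same time a dienolate of the pyranone carbonyl, and this anion takes up the chlorocarbonyl carbon of 7 at C8'', which forms C8''–C7'' and gives 8 as its enolate. The second charge of base removes the remaining C8''–H, the charge of the resulting dienolate is relayed through C8a'' to C4a'', and C4a'' adds to the magnesium-bound ester carbonyl C5'' in a 6-exo-trig Claisen condensation that closes ring D; loss of methoxide and tautomerisation of the cyclohexadienone give the aromatic 5'',7''-diol. The closest known reaction types are the lateral metalation and acylation of 2-alkyl-4-pyranones and the biomimetic Claisen cyclisation of 3,5,7-triketo esters to acylphloroglucinols, but the two have not been joined in one flask on an intact 2-benzylpyranone. No stereocentre is created, and the one in 8 disappears on aromatisation. The selectivity required is closure at C4a'': attack by C8'' or by the C7'' enolate oxygen would need a four-membered ring, so the tether length leaves C4a'' as the only site that leads to a six-membered carbocycle able to aromatise, and slow addition of close to one equivalent of 7 to the preformed anion suppresses a second acylation. A non-nucleophilic amide base in THF with MgBr2·OEt2, in place of an alkoxide in alcohol, keeps pyranone ring E closed, so that the aryl group cannot reach C6'' by ring opening and reclosure, while chelation and the gain of aromaticity compensate for the low electrophilicity of the enolised β-keto ester.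

Step 6
Reactants: 9 8-[2-(benzyloxy)-5-bromophenyl]-2-[4-(benzyloxy)phenyl]-5,7-dihydroxy-4H-chromen-4-one
Product: 10 5,7-bis(benzyloxy)-8-[2-(benzyloxy)-5-bromophenyl]-2-[4-(benzyloxy)phenyl]-4H-chromen-4-one
Conditions: BnBr (2.5 equiv), K2CO3 (4 equiv), DMF, 70 °C
Reagents that add atoms: benzyl bromide, BrCc1ccccc1
Why: Williamson ether synthesis at both phenols of ring D, with DMF and heat to break the hydrogen bond of 5''-OH to the carbonyl; phenoxide O-alkylation dominates over C-alkylation at C6''.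

Step 7
Reactants: 10 5,7-bis(benzyloxy)-8-[2-(benzyloxy)-5-bromophenyl]-2-[4-(benzyloxy)phenyl]-4H-chromen-4-one
Product: 11 5,7-bis(benzyloxy)-8-[2-(benzyloxy)-5-(4,4,5,5-tetramethyl-1,3,2-dioxaborolan-2-yl)phenyl]-2-[4-(benzyloxy)phenyl]-4H-chromen-4-one
Conditions: B2pin2 (1.3 equiv), Pd(dppf)Cl2 (5 mol %), KOAc (3 equiv), 1,4-dioxane, 90 °C
Reagents that add atoms: bis(pinacolato)diboron, CC1(C)OB(OC1(C)C)B1OC(C)(C)C(C)(C)O1
Why: Miyaura borylation: oxidative addition of the aryl bromide to zerovalent palladium, acetate-assisted transmetalation with the diboron reagent and reductive elimination, all compatible with the flavone and the benzyl ethers.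

Step 8
Reactants: 12 5,7-dihydroxy-4H-chromen-4-one
Product: 13 5-hydroxy-7-methoxy-4H-chromen-4-one
Conditions: MeI (1.1 equiv), K2CO3 (1.2 equiv), acetone, reflux
Reagents that add atoms: iodomethane, CI
Why: Williamson methylation that is selective for the acidic 7-OH, because the 5-OH is held in a hydrogen bond to the C4 carbonyl and is not alkylated by one equivalent of MeI in acetone.

Step 9
Reactants: 13 5-hydroxy-7-methoxy-4H-chromen-4-one
Product: 14 5-(benzyloxy)-7-methoxy-4H-chromen-4-one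
Conditions: BnBr (1.3 equiv), K2CO3 (2 equiv), DMF, 70 °C
Reagents that add atoms: benzyl bromide, BrCc1ccccc1
Why: Williamson benzylation of the hydrogen-bonded 5-OH, which needs the more forcing DMF and heat.

Step 10
Reactants: 11 5,7-bis(benzyloxy)-8-[2-(benzyloxy)-5-(4,4,5,5-tetramethyl-1,3,2-dioxaborolan-2-yl)phenyl]-2-[4-(benzyloxy)phenyl]-4H-chromen-4-one; 14 5-(benzyloxy)-7-methoxy-4H-chromen-4-one
Product: 15 5,7-bis(benzyloxy)-8-{2-(benzyloxy)-5-[5-(benzyloxy)-7-methoxy-4-oxo-4H-chromen-2-yl]phenyl}-2-[4-(benzyloxy)phenyl]-4H-chromen-4-one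
Conditions: 14 (1.5 equiv), Pd(OCOCF3)2 (10 mol %), DDQ (1.2 equiv), AcOH/DMSO/H2O, 60 °C
Reagents that add atoms: none
Why: Oxidative Heck (boron-Heck) arylation of a chromone at C2: the aryl group passes from boron to divalent palladium, adds to the β-carbon C2 of the enone by insertion of C2=C3, and β-hydride elimination from the palladium enolate restores the double bond, while DDQ returns zerovalent palladium to the divalent state.

Step 11
Reactants: 15 5,7-bis(benzyloxy)-8-{2-(benzyloxy)-5-[5-(benzyloxy)-7-methoxy-4-oxo-4H-chromen-2-yl]phenyl}-2-[4-(benzyloxy)phenyl]-4H-chromen-4-one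
Product: 16 sequoiaflavone, 8-[2-hydroxy-5-(5-hydroxy-7-methoxy-4-oxo-4H-chromen-2-yl)phenyl]-5,7-dihydroxy-2-(4-hydroxyphenyl)-4H-chromen-4-one
Conditions: H2 (1 atm), 10% Pd/C (palladium on carbon), THF/MeOH, rt
Reagents that add atoms: none
Why: Hydrogenolysis of the five benzyl aryl ethers on palladium, under conditions (1 atm, rt) that leave the methyl ether, the chromone carbonyls and the C2=C3 bonds untouched.

Compound list
1 | 1-[4-(benzyloxy)phenyl]ethanone | CC(=O)c1ccc(OCc2ccccc2)cc1 | starting material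
2 | 1-[4-(benzyloxy)phenyl]butane-1,3-dione | CC(=O)CC(=O)c1ccc(OCc2ccccc2)cc1 | intermediate
3 | 2-(5-bromo-2-hydroxyphenyl)acetic acid | OC(=O)Cc1cc(Br)ccc1O | starting material
4 | benzyl 2-[2-(benzyloxy)-5-bromophenyl]acetate | O=C(Cc1cc(Br)ccc1OCc1ccccc1)OCc1ccccc1 | intermediate
5 | 1-[2-(benzyloxy)-5-bromophenyl]-6-[4-(benzyloxy)phenyl]hexane-2,4,6-trione | O=C(Cc1cc(Br)ccc1OCc1ccccc1)CC(=O)CC(=O)c1ccc(OCc2ccccc2)cc1 | intermediate
6 | 2-[2-(benzyloxy)-5-bromobenzyl]-6-[4-(benzyloxy)phenyl]-4H-pyran-4-one | O=c1cc(Cc2cc(Br)ccc2OCc2ccccc2)oc(-c2ccc(OCc3ccccc3)cc2)c1 | intermediate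
7 | methyl 3-chloro-3-oxopropanoate | COC(=O)CC(=O)Cl | starting material
8 | methyl 4-[2-(benzyloxy)-5-bromophenyl]-4-{6-[4-(benzyloxy)phenyl]-4-oxo-4H-pyran-2-yl}-3-oxobutanoate (β-keto ester, racemic at C4) | COC(=O)CC(=O)C(c1cc(Br)ccc1OCc1ccccc1)c1cc(=O)cc(-c2ccc(OCc3ccccc3)cc2)o1 | intermediate (not isolated)
9 | 8-[2-(benzyloxy)-5-bromophenyl]-2-[4-(benzyloxy)phenyl]-5,7-dihydroxy-4H-chromen-4-one | O=c1cc(-c2ccc(OCc3ccccc3)cc2)oc2c(-c3cc(Br)ccc3OCc3ccccc3)c(O)cc(O)c12 | intermediate
10 | 5,7-bis(benzyloxy)-8-[2-(benzyloxy)-5-bromophenyl]-2-[4-(benzyloxy)phenyl]-4H-chromen-4-one | O=c1cc(-c2ccc(OCc3ccccc3)cc2)oc2c(-c3cc(Br)ccc3OCc3ccccc3)c(OCc3ccccc3)cc(OCc3ccccc3)c12 | intermediate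
11 | 5,7-bis(benzyloxy)-8-[2-(benzyloxy)-5-(4,4,5,5-tetramethyl-1,3,2-dioxaborolan-2-yl)phenyl]-2-[4-(benzyloxy)phenyl]-4H-chromen-4-one | O=c1cc(-c2ccc(OCc3ccccc3)cc2)oc2c(-c3cc(B4OC(C)(C)C(C)(C)O4)ccc3OCc3ccccc3)c(OCc3ccccc3)cc(OCc3ccccc3)c12 | intermediate
12 | 5,7-dihydroxy-4H-chromen-4-one | O=c1ccoc2cc(O)cc(O)c12 | starting material
13 | 5-hydroxy-7-methoxy-4H-chromen-4-one | COc1cc(O)c2c(=O)ccoc2c1 | intermediate
14 | 5-(benzyloxy)-7-methoxy-4H-chromen-4-one | COc1cc(OCc2ccccc2)c2c(=O)ccoc2c1 | intermediate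
15 | 5,7-bis(benzyloxy)-8-{2-(benzyloxy)-5-[5-(benzyloxy)-7-methoxy-4-oxo-4H-chromen-2-yl]phenyl}-2-[4-(benzyloxy)phenyl]-4H-chromen-4-one | COc1cc(OCc2ccccc2)c2c(=O)cc(-c3ccc(OCc4ccccc4)c(-c4c(OCc5ccccc5)cc(OCc5ccccc5)c5c(=O)cc(-c6ccc(OCc7ccccc7)cc6)oc45)c3)oc2c1 | intermediate
16 | sequoiaflavone, 8-[2-hydroxy-5-(5-hydroxy-7-methoxy-4-oxo-4H-chromen-2-yl)phenyl]-5,7-dihydroxy-2-(4-hydroxyphenyl)-4H-chromen-4-one | COc1cc(O)c2c(=O)cc(-c3ccc(O)c(-c4c(O)cc(O)c5c(=O)cc(-c6ccc(O)cc6)oc45)c3)oc2c1 | target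

Total step count: 11.
Longest linear sequence: 8 steps (steps 1, 3, 4, 5, 6, 7, 10, 11; the branch through step 2 is equally long).

Steps most likely to fail

1. Step 5 (proposed new method). What may go wrong: dehydrochlorination of 7 by the lateral carbanion or by the amide base in place of C-acylation; O-acylation or a second acylation; stalling of the Claisen closure once the β-keto ester is enolised. The fallback uses known chemistry, gives up the benzannulation and makes the C3'–C8'' bond by cross-coupling; it sets out from 12 and returns at 10. Both phenols of 12 are benzylated (BnBr, K2CO3, DMF, 70 °C) to give 5,7-bis(benzyloxy)-4H-chromen-4-one F1. Oxidative Heck arylation of F1 with commercial [4-(benzyloxy)phenyl]boronic acid under the conditions of step 10 should give 5,7-bis(benzyloxy)-2-[4-(benzyloxy)phenyl]-4H-chromen-4-one F2. Electrophilic iodination (I2, AgOCOCF3, CH2Cl2, 0 °C), which 5,7-dialkoxyflavones undergo at C8, should give 5,7-bis(benzyloxy)-2-[4-(benzyloxy)phenyl]-8-iodo-4H-chromen-4-one F3. Suzuki–Miyaura coupling of F3 with commercial [2-(benzyloxy)-5-bromophenyl]boronic acid (Pd(PPh3)4, K2CO3, DME/H2O, 80 °C), in which the aryl iodide should react ahead of the aryl bromide, gives 10.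

2. Step 3. What may go wrong: proton transfer from the benzylic CH2 of ester 4 to the dianion in place of acylation, followed by self-condensation of the ester enolate. The fallback replaces the carbanion acylation by a neutral acylketene cycloaddition; it sets out from 4, with 1 as the partner, and returns at 6. Saponification of 4 (LiOH, THF/H2O, rt) gives 2-[2-(benzyloxy)-5-bromophenyl]acetic acid F4. Coupling of F4 with Meldrum's acid (DCC, DMAP, CH2Cl2, 0 °C to rt) gives 5-{2-[2-(benzyloxy)-5-bromophenyl]-1-hydroxyethylidene}-2,2-dimethyl-1,3-dioxane-4,6-dione F5. Ketone 1 is converted (Me3SiOTf, Et3N, CH2Cl2, 0 °C) into ({1-[4-(benzyloxy)phenyl]ethenyl}oxy)(trimethyl)silane F6. Heating F5 with F6 in toluene at 100 °C should release acetone and CO2 to give the acylketene 4-[2-(benzyloxy)-5-bromophenyl]-3-oxobut-1-en-1-one F7, which F6 should trap in a hetero-Diels–Alder reaction as racemic 6-[2-(benzyloxy)-5-bromobenzyl]-2-[4-(benzyloxy)phenyl]-2-[(trimethylsilyl)oxy]-2,3-dihydro-4H-pyran-4-one F8. TsOH·H2O in CH2Cl2 then eliminates trimethylsilanol from F8 to give 6.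

3. Step 10. What may go wrong: protodeboronation of the electron-rich aryl boronate in the acidic medium, homocoupling of the boronate, or arrest after conjugate addition without β-hydride elimination. The fallback is the classical chalcone route without boron; it sets out from 10 and returns at 15. Palladium-catalysed formylation of 10 (Pd(OAc)2, di(1-adamantyl)-n-butylphosphine, CO/H2 5 bar, TMEDA, toluene, 100 °C) gives 3-{5,7-bis(benzyloxy)-2-[4-(benzyloxy)phenyl]-4-oxo-4H-chromen-8-yl}-4-(benzyloxy)benzaldehyde F9. Mono-benzylation of commercial 1-(2,6-dihydroxy-4-methoxyphenyl)ethanone (BnBr 1.0 equiv, K2CO3, acetone, reflux) gives 1-[2-(benzyloxy)-6-hydroxy-4-methoxyphenyl]ethanone F10. Claisen–Schmidt condensation of F9 with F10 (KOH, EtOH/THF, rt) gives (E)-1-[2-(benzyloxy)-6-hydroxy-4-methoxyphenyl]-3-(3-{5,7-bis(benzyloxy)-2-[4-(benzyloxy)phenyl]-4-oxo-4H-chromen-8-yl}-4-(benzyloxy)phenyl)prop-2-en-1-one F11. Oxidative cyclisation of F11 (I2 cat., DMSO, 120 °C) gives 15.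

Further compounds
F1 | step 5 | 5,7-bis(benzyloxy)-4H-chromen-4-one | O=c1ccoc2cc(OCc3ccccc3)cc(OCc3ccccc3)c12
F2 | step 5 | 5,7-bis(benzyloxy)-2-[4-(benzyloxy)phenyl]-4H-chromen-4-one | O=c1cc(-c2ccc(OCc3ccccc3)cc2)oc2cc(OCc3ccccc3)cc(OCc3ccccc3)c12
F3 | step 5 | 5,7-bis(benzyloxy)-2-[4-(benzyloxy)phenyl]-8-iodo-4H-chromen-4-one | O=c1cc(-c2ccc(OCc3ccccc3)cc2)oc2c(I)c(OCc3ccccc3)cc(OCc3ccccc3)c12
F4 | step 3 | 2-[2-(benzyloxy)-5-bromophenyl]acetic acid | OC(=O)Cc1cc(Br)ccc1OCc1ccccc1
F5 | step 3 | 5-{2-[2-(benzyloxy)-5-bromophenyl]-1-hydroxyethylidene}-2,2-dimethyl-1,3-dioxane-4,6-dione | CC1(C)OC(=O)C(=C(O)Cc2cc(Br)ccc2OCc2ccccc2)C(=O)O1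
F6 | step 3 | ({1-[4-(benzyloxy)phenyl]ethenyl}oxy)(trimethyl)silane | C=C(O[Si](C)(C)C)c1ccc(OCc2ccccc2)cc1
F7 | step 3 | 4-[2-(benzyloxy)-5-bromophenyl]-3-oxobut-1-en-1-one (acylketene, transient) | O=C=CC(=O)Cc1cc(Br)ccc1OCc1ccccc1
F8 | step 3 | 6-[2-(benzyloxy)-5-bromobenzyl]-2-[4-(benzyloxy)phenyl]-2-[(trimethylsilyl)oxy]-2,3-dihydro-4H-pyran-4-one (racemic) | C[Si](C)(C)OC1(c2ccc(OCc3ccccc3)cc2)CC(=O)C=C(Cc2cc(Br)ccc2OCc2ccccc2)O1
F9 | step 10 | 3-{5,7-bis(benzyloxy)-2-[4-(benzyloxy)phenyl]-4-oxo-4H-chromen-8-yl}-4-(benzyloxy)benzaldehyde | O=Cc1ccc(OCc2ccccc2)c(-c2c(OCc3ccccc3)cc(OCc3ccccc3)c3c(=O)cc(-c4ccc(OCc5ccccc5)cc4)oc23)c1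
F10 | step 10 | 1-[2-(benzyloxy)-6-hydroxy-4-methoxyphenyl]ethanone | CC(=O)c1c(O)cc(OC)cc1OCc1ccccc1
F11 | step 10 | (E)-1-[2-(benzyloxy)-6-hydroxy-4-methoxyphenyl]-3-(3-{5,7-bis(benzyloxy)-2-[4-(benzyloxy)phenyl]-4-oxo-4H-chromen-8-yl}-4-(benzyloxy)phenyl)prop-2-en-1-one | COc1cc(O)c(C(=O)/C=C/c2ccc(OCc3ccccc3)c(-c3c(OCc4ccccc4)cc(OCc4ccccc4)c4c(=O)cc(-c5ccc(OCc6ccccc6)cc5)oc34)c2)c(OCc2ccccc2)c1
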